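Compound numbers are those of the steps and of the compound list below.

## Analysis of the target

Quercetin 3,3'-bissulfate 18 is a flavonol: a 4H-chromen-4-one (benzo ring A fused to the γ-pyranone ring C) with the catechol-derived ring B on C2 and oxygen on C3, C5, C7, C3' and C4'. The molecule is flat and achiral, so any sp3 centre that appears on the way (C3 of an open-chain precursor) only has to be erased when ring C becomes aromatic. The sensitive groups are the two sulfate monoesters, an enol-type one on O3 and an aryl one on O3'; they are strong acids, are hydrolysed under acidic conditions, make the compound very polar, and rule out Lewis acids and most silica chromatography once they are present. The free hydroxyls on O4', O5 and O7 make the compound an oxidisable polyphenol. The difficulty is therefore not the carbon skeleton but the differentiation of five oxygens: O3 and O3' sulfated, O4', O5 and O7 free, with O3' and O4' adjacent and chemically similar. This argues for building the skeleton from parts in which each oxygen already carries the right protecting group, and for groups on O4', O5 and O7 that leave last under neutral conditions. The strategy rests on one feature: C4 is a lone carbonyl carbon between C4a of ring A, whose 1,3,5-trioxygenated pattern is threefold symmetric until O1 is singled out, and the oxygenated C3, so that C4 can be supplied as carbon monoxide between an aryl iodide and a ketone enolate.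

## Retrosynthetic reasoning

18 to 17. The three aryl O–benzyl bonds on O4', O5 and O7 are cut last. Once sulfate monoesters are present, Brønsted and Lewis acids are excluded, whereas neutral hydrogenolysis leaves an S–O ester alone. The forward step only has to remove three benzyl groups from 17 without reducing the pyranone.

17 to 16. The two O–S bonds on O3 and O3' are cut together. In 16 these are the only free hydroxyls, so the regiochemistry of sulfation is decided by the protecting-group pattern and not by small reactivity differences among flavonol hydroxyls. The forward reaction must be exhaustive and must include the chelated O3–H.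

16 to 14. Ring C is opened at O1–C2 and the methoxymethyl groups are returned to O3 and O3'. This gives the ortho-hydroxyaryl 1,3-diketone 14, in which every carbon of ring C already has its final oxidation level (C2 and C4 carbonyls, C3 oxygenated). Closure is then a cyclodehydration through hemiketal 15, and no later oxidation of ring C is needed. One acidic operation should unmask both hydroxyls and close the ring; the only stereocentre of 14 disappears here.

14 to 13. The free ring A hydroxyl of 14 is traced back to a benzyl ether, which gives 13 with three identical ethers on ring A. The cut is placed at an ortho oxygen because only an ortho ether can be held together with the C4 carbonyl by a chelating Lewis acid. The two ortho ethers of 13 are equivalent, so it does not matter which one is lost.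

13 to 3, 10 and 11. Both C–C bonds of C4 are cut: C4a–C4 and C4–C3. C4 then is carbon monoxide 11. What remains is the aryl iodide 3, symmetric apart from its iodine, and the ketone 10, which carries ring B, C2, C3 and the protected O3. A single cut at C2–C3 (acyl transfer of the Baker–Venkataraman kind) would require ring A to be differentiated, with one free and two protected hydroxyls, before the coupling. Cutting on both sides of C4 postpones that differentiation to 13, where the new carbonyl directs it. The forward reaction has to insert 11 before the aryl group couples and has to stop after one acylation.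

3 to 2 to 1. The C–I bond is cut (electrophilic iodination of 2, one product by symmetry), then the three O–benzyl bonds, back to triacetate 1, from which the phenoxides can be released one at a time.

10 to 9 to 6 to 5 to 4. The O3 acetal is removed (9), the C3–O3 bond is cut (α-hydroxylation of methyl ketone 6 through silyl enol ether 7 and silyloxy ketone 8), the O3' acetal is removed (5), and last the O4'–benzyl bond is cut to reach 4. This last cut is where O3' and O4' are told apart: in 4 the hydroxyl para to the acetyl group is the more acidic and is benzylated first. Enolate 12 of ketone 10 is the nucleophile of the key step.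

## Alternatives that were turned down

Alternative 1: Semisynthesis with a cyclic sulfate across O3' and O4'.
- Disconnection: only O–S bonds. The whole skeleton comes from quercetin A5, and the two ring B oxygens are tied to one sulfur so that ring opening, not a protecting group, distinguishes them.
- Forward key step: the catechol of the 5,7-di-O-benzyl flavonol A2, whose O3 already bears a sulfate masked as its 2,2,2-trichloroethyl diester, is bridged by 1,1'-sulfonyldiimidazole A3 with the base Cs2CO3 A4. This forms O3'–S and O4'–S and gives the five-membered cyclic sulfate A1. Hydrolytic opening is then meant to leave sulfur on O3'; reductive loss of the trichloroethyl group and hydrogenolysis would finish.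
- For it: no C–C bond has to be made and A5 is cheap. The opening has a rational bias, because the O4' phenoxide is conjugated through C2 with the C4 carbonyl and is the better leaving group.
- Against it:
  - The bias rests on a small difference in leaving-group ability, so opening that leaves sulfur on O4' is to be expected alongside, and two regioisomeric sulfate salts are very hard to separate.
  - A catechol cyclic sulfate such as A1 is a strained, highly electrophilic ester that may not survive the carbonate base A4 and the azole released from A3.
  - The neutral sulfate diester on the enolic O3 of A2 and A1 is itself an electrophile.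
  - A2 is not close to A5: benzylating the chelated O5 while O3 and the catechol stay free needs several protection and deprotection steps.
- Comparison: alternative 1 is stronger on step count and needs neither a transition metal nor carbon monoxide 11, provided every selective step works. The chosen strategy offers regiochemistry fixed by construction instead. O3' and O4' are told apart on the small ketone 4, where the acidity difference is large and a wrong isomer is removed at once, and in 16 only the two hydroxyls to be sulfated are free.

Alternative 2: Biomimetic polyketide closure.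
- Disconnection: the ring A bond C4a–C5 and the ring C bond O1–C2. This leads back to the open-chain cinnamoyl triketo ester A7, in which ring B with C2 and C3 comes from a cinnamoyl group and ring A from three acetate units.
- Forward key step: the chelating base Mg(OMe)2 A8 in its parent alcohol effects an intramolecular Claisen condensation of A7 (chain carbon C6 onto the ester carbon; ring A closes). A ring A hydroxyl then adds to the enone (ring C closes) to give the racemic flavanone A6.
- For it: two rings and two skeletal bonds are formed in one operation from an acyclic precursor, which is more than the chosen key step achieves. No ring A protecting groups are needed at that stage, and with A8 as the only reagent no palladium or gas is used.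
- Against it:
  - A7 is a 3,5,7-triketo ester that must be assembled by polyanion acylations.
  - A7 has competing closures: aldol closure of its C2 onto C7, lactonisation of an enol oxygen onto the ester, and enolate addition to the cinnamoyl double bond.
  - A6 is at the flavanone oxidation level and has no oxygen on C3. Dehydrogenation of C2–C3, hydroxylation of C3 and benzylation of O5 and O7 (O5 chelated) must follow, roughly four extra steps before the same endgame, with the oxidations carried out on an electron-rich aryl ether.
- Comparison: alternative 2 is stronger in the complexity its key step generates. The chosen strategy brings every carbon of ring C in at its final oxidation level, with O3 present and protected orthogonally to the benzyl ethers, and reaches 16 two steps after the key bond formation.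

Alternative 3: ortho-Quinone methide cycloaddition.
- Disconnection: C3–C4 and O1–C2 of ring C, with C4 at the methylene level. Ring A becomes the ortho-quinone methide A13, and ring B with C2 and C3 becomes the silyl enol ether A11.
- Forward key step: hydride from NaBH4 A12 turns the aldehyde of the O-Boc salicylaldehyde A10 into a benzylic alkoxide, which takes over the Boc group from the phenol oxygen and then loses it as a carbonate leaving group. The resulting A13 adds A11 in an inverse-demand hetero-[4+2] cycloaddition to give the chroman A9 as a mixture of racemic diastereomers.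
- For it: ring C closes in the key step with both bonds formed at once, and the regiochemistry follows from the polarity of the partners. O3 and the C2 oxygen are in place, the conditions are mild and free of transition metals, and A11 would be one step from ketone 10.
- Against it:
  - C4 of A9 is a CH2 group, so a benzylic oxidation to the carbonyl and elimination of the C2 silyloxy group to form the C2–C3 double bond remain. That oxidation must be selective in the presence of benzyl ether CH2 groups and an electron-rich ring.
  - The hydride reagent A12 that generates A13 also reduces it, in competition with the hindered trisubstituted enol ether A11.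
  - A10 requires a desymmetrised, formylated ring A (one carbonate, two benzyl ethers), which is the differentiation the chosen route obtains from chelation in step 8.
- Comparison: alternative 3 is stronger in that its key step closes ring C directly with inherently certain regiochemistry. The chosen strategy installs C4 as a carbonyl from the start, so nothing is oxidised late next to benzyl ethers, and its ring A partner needs no desymmetrisation before the coupling.

Key step: step 7

Assumption: the target is drawn as the free bis(hydrogen sulfate), so 17 and 18 are written in that neutral form, although such monoesters would be made, purified and stored as their ammonium or alkali salts.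

## Route

Step 1
Reactants: 1 benzene-1,3,5-triyl triacetate
Product: 2 1,3,5-tris(benzyloxy)benzene
Conditions: BnCl (3.3 equiv), NaH (6.5 equiv), H2O (3 equiv, slow addition), DMF, 0 °C to rt
Reagents that add atoms: benzyl chloride, ClCc1ccccc1
Why: Williamson etherification with slow deacetylation in the flask: hydroxide made from NaH and water unmasks one phenoxide at a time, and each is O-benzylated before a polyanion prone to C-benzylation can build up.

Step 2
Reactants: 2 1,3,5-tris(benzyloxy)benzene
Product: 3 1,3,5-tris(benzyloxy)-2-iodobenzene
Conditions: N-iodosuccinimide (1.0 equiv), DMF, 0 °C to rt, dark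
Reagents that add atoms: N-iodosuccinimide, O=C1CCC(=O)N1I
Why: Electrophilic aromatic iodination of a triply activated ring; the three free positions are equivalent, so only one mono-iodide can form, and one equivalent of reagent at low temperature should limit a second iodination.

Step 3
Reactants: 4 1-(3,4-dihydroxyphenyl)ethan-1-one (3',4'-dihydroxyacetophenone)
Product: 5 1-[4-(benzyloxy)-3-hydroxyphenyl]ethan-1-one
Conditions: BnBr (1.05 equiv), NaHCO3, NaI (cat.), DMF, 40 °C
Reagents that add atoms: benzyl bromide, BrCc1ccccc1
Why: Williamson etherification under weak-base control: the hydroxyl para to the acetyl group is the more acidic, so hydrogencarbonate ionises it preferentially and benzylation should occur on O4; any 3-O or bis-benzyl material is removed here on a small molecule.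

Step 4
Reactants: 5 1-[4-(benzyloxy)-3-hydroxyphenyl]ethan-1-one
Product: 6 1-[4-(benzyloxy)-3-(methoxymethoxy)phenyl]ethan-1-one
Conditions: MOMCl, iPr2NEt, CH2Cl2, 0 °C to rt
Reagents that add atoms: chloromethyl methyl ether, COCCl
Why: O-Alkylation of the remaining phenol to its methoxymethyl acetal with a hindered amine base; the methyl ketone is not affected.

Step 5
Reactants: 6 1-[4-(benzyloxy)-3-(methoxymethoxy)phenyl]ethan-1-one
Product: 9 1-[4-(benzyloxy)-3-(methoxymethoxy)phenyl]-2-hydroxyethan-1-one, via silyl enol ether 7 (not isolated), via silyloxy ketone 8 (not isolated)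
Conditions: LiN(SiMe3)2, THF, −78 °C; Me3SiCl, −78 to 0 °C; crude 7: mCPBA, NaHCO3, CH2Cl2, 0 °C; then 10% aq. citric acid, THF–MeOH, rt
Reagents that add atoms: m-chloroperoxybenzoic acid, O=C(OO)c1cccc(Cl)c1 (the oxygen atom); chlorotrimethylsilane, C[Si](C)(C)Cl (in 7 and 8 only)
Why: Rubottom oxidation: the kinetic enolate is trapped as 7, epoxidation by the peracid and a 1,4-silyl shift give 8, and mild acid removes the silyl group without touching the aryl acetal; the silyl enol ether is far more nucleophilic toward the peracid than the dialkoxyarene.

Step 6
Reactants: 9 1-[4-(benzyloxy)-3-(methoxymethoxy)phenyl]-2-hydroxyethan-1-one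
Product: 10 1-[4-(benzyloxy)-3-(methoxymethoxy)phenyl]-2-(methoxymethoxy)ethan-1-one
Conditions: MOMCl, iPr2NEt, CH2Cl2, 0 °C to rt
Reagents that add atoms: chloromethyl methyl ether, COCCl
Why: O-Alkylation of the primary ketol hydroxyl under amine base; the product has one enolisable position, the carbon that becomes C3, next to the protected O3.

Step 7
Reactants: 3 1,3,5-tris(benzyloxy)-2-iodobenzene; 10 1-[4-(benzyloxy)-3-(methoxymethoxy)phenyl]-2-(methoxymethoxy)ethan-1-one; 11 carbon monoxide
Product: 13 racemic 1-[2,4,6-tris(benzyloxy)phenyl]-3-[4-(benzyloxy)-3-(methoxymethoxy)phenyl]-2-(methoxymethoxy)propane-1,3-dione, via sodium enolate 12 (not isolated)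
Conditions: 10 (2.0 equiv), NaN(SiMe3)2 (2.0 equiv), 1,4-dioxane, rt; then 3 (1.0 equiv), Pd(OAc)2 (5 mol %), Xantphos (6 mol %), CO (2 bar), 80 °C; aq. NH4Cl
Reagents that add atoms: none
Why: Zerovalent palladium, generated in the flask from divalent Pd(OAc)2, Xantphos and CO, inserts into the C–I bond of 3; in the resulting arylpalladium iodide the two ortho benzyloxy groups slow any coupling at the aryl carbon, whereas migratory insertion of 11 relieves the congestion and gives the aroylpalladium iodide (C4a–C4). Enolate 12 replaces iodide on palladium, and reductive elimination from the carbon-bound aroyl(enolate) complex, helped by the wide bite angle of Xantphos, forms C4–C3 and returns zerovalent palladium. The closest known reaction type is the palladium-catalysed carbonylative α-arylation of aryl ketones with aryl iodides to 1,3-diketones; the pairing of a di-ortho-substituted iodide with an α-alkoxy ketone has to be regarded as untested. No ring is closed. The one new stereocentre, C3, forms without control as a racemate, which is acceptable because it becomes trigonal when ring C aromatises in step 9. Three selectivities are needed: carbonylative over direct arylation (secured by the di-ortho substitution of 3 and the CO atmosphere), a single site of enolisation (10 has only the C3 methylene), and one acylation only (13 is more acidic than 10 and is converted by the second equivalent of 12 into an unreactive diketonate, which is why two equivalents of 10 and base are used and surplus 10 is recovered). NaN(SiMe3)2 is used and not NaOC(CH3)3, because free tert-butoxide would capture the aroylpalladium as the tert-butyl ester, a path absent from ordinary α-arylation, whereas the silylamine by-product is a poor nucleophile.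

Step 8
Reactants: 13 racemic 1-[2,4,6-tris(benzyloxy)phenyl]-3-[4-(benzyloxy)-3-(methoxymethoxy)phenyl]-2-(methoxymethoxy)propane-1,3-dione
Product: 14 racemic 1-[2,4-bis(benzyloxy)-6-hydroxyphenyl]-3-[4-(benzyloxy)-3-(methoxymethoxy)phenyl]-2-(methoxymethoxy)propane-1,3-dione
Conditions: MgBr2·OEt2 (3 equiv), toluene–Et2O, 80 °C; then 1 M HCl
Reagents that add atoms: none
Why: Chelation-controlled ether cleavage: magnesium held between the C4 carbonyl and an ortho ether oxygen activates that benzyl group for attack by bromide, while benzyl ethers without an ortho carbonyl (para on ring A, ring B) are not activated; after the first cleavage the magnesium phenolate ties up the carbonyl, so the second, equivalent ortho ether should remain.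

Step 9
Reactants: 14 racemic 1-[2,4-bis(benzyloxy)-6-hydroxyphenyl]-3-[4-(benzyloxy)-3-(methoxymethoxy)phenyl]-2-(methoxymethoxy)propane-1,3-dione
Product: 16 5,7-bis(benzyloxy)-2-[4-(benzyloxy)-3-hydroxyphenyl]-3-hydroxy-4H-chromen-4-one (4',5,7-tri-O-benzylquercetin), via cyclic hemiketal 15 (not isolated)
Conditions: HCl (1.25 M in MeOH), THF, 50 °C, argon
Reagents that add atoms: none
Why: Acid-catalysed transacetalisation removes both methoxymethyl groups, the ring A phenol adds to the C2 carbonyl to give hemiketal 15, and loss of water gives the aromatic γ-pyranone (cyclodehydration of an ortho-hydroxyaryl 1,3-diketone, as in the last stage of a Baker–Venkataraman flavone synthesis); aryl benzyl ethers tolerate these conditions, and the racemic C3 centre becomes trigonal.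

Step 10
Reactants: 16 5,7-bis(benzyloxy)-2-[4-(benzyloxy)-3-hydroxyphenyl]-3-hydroxy-4H-chromen-4-one
Product: 17 5,7-bis(benzyloxy)-2-[4-(benzyloxy)-3-(sulfooxy)phenyl]-4-oxo-4H-chromen-3-yl hydrogen sulfate
Conditions: SO3·NMe3 (8 equiv), Et3N, DMF, 60 °C
Reagents that add atoms: sulfur trioxide–trimethylamine complex, C[N+](C)(C)S(=O)(=O)[O-]
Why: O-Sulfation by an amine-complexed SO3; only O3 and O3' are free, so exhaustive sulfation fixes the regiochemistry, and excess reagent with gentle heating is used because O3–H is hydrogen-bonded to the C4 carbonyl.

Step 11
Reactants: 17 5,7-bis(benzyloxy)-2-[4-(benzyloxy)-3-(sulfooxy)phenyl]-4-oxo-4H-chromen-3-yl hydrogen sulfate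
Product: 18 5,7-dihydroxy-2-[4-hydroxy-3-(sulfooxy)phenyl]-4-oxo-4H-chromen-3-yl hydrogen sulfate (quercetin 3,3'-bissulfate)
Conditions: H2 (1 atm), 10% Pd/C, MeOH–THF, rt
Reagents that add atoms: none
Why: Hydrogenolysis of three aryl benzyl ethers over palladium on carbon; sulfate monoesters, kept as salts under neutral conditions, are inert to hydrogenolysis, and the tetrasubstituted C2=C3 bond of the pyranone should not be reduced under these mild conditions.

## Compound list

1 | benzene-1,3,5-triyl triacetate | CC(=O)Oc1cc(OC(C)=O)cc(OC(C)=O)c1 | starting material
2 | 1,3,5-tris(benzyloxy)benzene | c1ccc(COc2cc(OCc3ccccc3)cc(OCc3ccccc3)c2)cc1 | intermediate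
3 | 1,3,5-tris(benzyloxy)-2-iodobenzene | Ic1c(OCc2ccccc2)cc(OCc2ccccc2)cc1OCc1ccccc1 | intermediate
4 | 1-(3,4-dihydroxyphenyl)ethan-1-one | CC(=O)c1ccc(O)c(O)c1 | starting material
5 | 1-[4-(benzyloxy)-3-hydroxyphenyl]ethan-1-one | CC(=O)c1ccc(OCc2ccccc2)c(O)c1 | intermediate
6 | 1-[4-(benzyloxy)-3-(methoxymethoxy)phenyl]ethan-1-one | CC(=O)c1ccc(OCc2ccccc2)c(OCOC)c1 | intermediate
7 | ({1-[4-(benzyloxy)-3-(methoxymethoxy)phenyl]ethenyl}oxy)trimethylsilane | C=C(O[Si](C)(C)C)c1ccc(OCc2ccccc2)c(OCOC)c1 | intermediate
8 | 1-[4-(benzyloxy)-3-(methoxymethoxy)phenyl]-2-(trimethylsilyloxy)ethan-1-one | C[Si](C)(C)OCC(=O)c1ccc(OCc2ccccc2)c(OCOC)c1 | intermediate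
9 | 1-[4-(benzyloxy)-3-(methoxymethoxy)phenyl]-2-hydroxyethan-1-one | OCC(=O)c1ccc(OCc2ccccc2)c(OCOC)c1 | intermediate
10 | 1-[4-(benzyloxy)-3-(methoxymethoxy)phenyl]-2-(methoxymethoxy)ethan-1-one | COCOCC(=O)c1ccc(OCc2ccccc2)c(OCOC)c1 | intermediate
11 | carbon monoxide | [C-]#[O+] | starting material
12 | sodium (Z)-1-[4-(benzyloxy)-3-(methoxymethoxy)phenyl]-2-(methoxymethoxy)ethen-1-olate | COCO/C=C(\[O-])c1ccc(OCc2ccccc2)c(OCOC)c1.[Na+] | intermediate
13 | racemic 1-[2,4,6-tris(benzyloxy)phenyl]-3-[4-(benzyloxy)-3-(methoxymethoxy)phenyl]-2-(methoxymethoxy)propane-1,3-dione | COCOC(C(=O)c1c(OCc2ccccc2)cc(OCc2ccccc2)cc1OCc1ccccc1)C(=O)c1ccc(OCc2ccccc2)c(OCOC)c1 | intermediate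
14 | racemic 1-[2,4-bis(benzyloxy)-6-hydroxyphenyl]-3-[4-(benzyloxy)-3-(methoxymethoxy)phenyl]-2-(methoxymethoxy)propane-1,3-dione | COCOC(C(=O)c1c(O)cc(OCc2ccccc2)cc1OCc1ccccc1)C(=O)c1ccc(OCc2ccccc2)c(OCOC)c1 | intermediate
15 | 5,7-bis(benzyloxy)-2-[4-(benzyloxy)-3-hydroxyphenyl]-2,3-dihydroxychroman-4-one (racemic, mixture of diastereomers) | O=C1C(O)C(O)(c2ccc(OCc3ccccc3)c(O)c2)Oc2cc(OCc3ccccc3)cc(OCc3ccccc3)c12 | intermediate
16 | 5,7-bis(benzyloxy)-2-[4-(benzyloxy)-3-hydroxyphenyl]-3-hydroxy-4H-chromen-4-one | O=c1c(O)c(-c2ccc(OCc3ccccc3)c(O)c2)oc2cc(OCc3ccccc3)cc(OCc3ccccc3)c12 | intermediate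
17 | 5,7-bis(benzyloxy)-2-[4-(benzyloxy)-3-(sulfooxy)phenyl]-4-oxo-4H-chromen-3-yl hydrogen sulfate | O=c1c(OS(=O)(=O)O)c(-c2ccc(OCc3ccccc3)c(OS(=O)(=O)O)c2)oc2cc(OCc3ccccc3)cc(OCc3ccccc3)c12 | intermediate
18 | 5,7-dihydroxy-2-[4-hydroxy-3-(sulfooxy)phenyl]-4-oxo-4H-chromen-3-yl hydrogen sulfate (quercetin 3,3'-bissulfate) | O=c1c(OS(=O)(=O)O)c(-c2ccc(O)c(OS(=O)(=O)O)c2)oc2cc(O)cc(O)c12 | target

## Step count and least certain steps

Total step count: 11 steps. Longest linear sequence: 9 steps (4 to 18 through steps 3 to 11); the ring A branch (steps 1 and 2) joins at step 7.

Step 7 (key step). The most likely failure is capture of the aroylpalladium intermediate on oxygen of the chelated α-alkoxy enolate, giving enol ester formation in place of C-acylation. The second is a coupling so slow at the doubly ortho-substituted aroyl centre that hydrodeiodination of 3 takes over. Both follow from the congestion around C4 and from the O-nucleophilic character of 12. The fallback forms the same two bonds by polar chemistry; it sets out from 2 and 10 and returns at 13. Vilsmeier–Haack formylation of 2 (POCl3, DMF) should give 2,4,6-tris(benzyloxy)benzaldehyde F1. The lithium enolate of 10 (LiN(SiMe3)2, THF, −78 °C) should add to it to give the aldol adduct 1-[4-(benzyloxy)-3-(methoxymethoxy)phenyl]-3-hydroxy-2-(methoxymethoxy)-3-[2,4,6-tris(benzyloxy)phenyl]propan-1-one F2 as a mixture of racemic diastereomers. Oxidation of the secondary benzylic alcohol with Dess–Martin periodinane (NaHCO3 buffer, CH2Cl2) then gives 13. An aldehyde can only be attacked at carbon, so the O- versus C-acylation question does not arise.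

Step 8. The most likely failure is unselective ether cleavage: the Lewis acid may strip the chelated methoxymethyl acetals as fast as the ortho benzyl ether, or the aryl ketone, twisted out of the ring plane by its two ortho substituents, may chelate too weakly for the benzyl cleavage to proceed. Loss of acetals alone would be harmless, since step 9 removes them. The fallback singles out the future O1 before the coupling; it sets out from 1 and returns at 16. Benzylation of 1 with two equivalents of benzyl chloride under the conditions of step 1, then hydrolysis of the remaining acetate (aqueous NaOH), should give 3,5-bis(benzyloxy)phenol F3. Iodination of its phenoxide (I2, NaHCO3, THF–H2O, 0 °C) is expected to go mainly ortho to the hydroxyl, the position between the two benzyloxy groups being more hindered; after removal of material iodinated at the other position this gives 3,5-bis(benzyloxy)-2-iodophenol F4. MOMCl and iPr2NEt then give 1,5-bis(benzyloxy)-2-iodo-3-(methoxymethoxy)benzene F5. The conditions of step 7 with 10 and 11 should convert it into racemic 1-[2,4-bis(benzyloxy)-6-(methoxymethoxy)phenyl]-3-[4-(benzyloxy)-3-(methoxymethoxy)phenyl]-2-(methoxymethoxy)propane-1,3-dione F6, and the conditions of step 9 remove all three acetals and close ring C to 16. The cost is a regioisomer separation at the stage of the iodophenol.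

Step 9. The most likely failure is degradation at the α-hydroxy-1,3-diketone stage: retro-Claisen cleavage by the alcohol solvent or air oxidation of the enediol tautomer before the ring has closed. Electrophilic attack of released formaldehyde equivalents on ring A is a lesser concern. Partial loss of the 5-O-benzyl group would be tolerable, because the chelated hydroxyl that results is the least reactive toward sulfation. The fallback closes the ring before unmasking; it sets out from 14 and returns at 16. Buffered cyclodehydration (NaOAc, AcOH, 100 °C) should give 5,7-bis(benzyloxy)-2-[4-(benzyloxy)-3-(methoxymethoxy)phenyl]-3-(methoxymethoxy)-4H-chromen-4-one F7, in which no 1,3-diketone remains; an acetal lost already at this stage is of no consequence. The acetals are then removed with HCl in MeOH–THF to give 16.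

Step 10. The most likely failure is incomplete sulfation at O3, which is hydrogen-bonded to the C4 carbonyl and flanked by ring B, or hydrolytic loss of this enol-type sulfate during work-up and purification of a very polar salt. The fallback uses neutral sulfate diesters; it sets out from 16 and returns at 17. 2,2,2-Trichloroethyl chlorosulfate with Et3N and DMAP in THF should give 5,7-bis(benzyloxy)-2-{4-(benzyloxy)-3-[(2,2,2-trichloroethoxy)sulfonyloxy]phenyl}-4-oxo-4H-chromen-3-yl 2,2,2-trichloroethyl sulfate F8, a neutral compound that can be chromatographed on silica. Zn dust and HCO2NH4 in MeOH then remove both trichloroethyl groups by reductive fragmentation to give 17.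

## Further compounds

F1 | step 7 | 2,4,6-tris(benzyloxy)benzaldehyde | O=Cc1c(OCc2ccccc2)cc(OCc2ccccc2)cc1OCc1ccccc1
F2 | step 7 | 1-[4-(benzyloxy)-3-(methoxymethoxy)phenyl]-3-hydroxy-2-(methoxymethoxy)-3-[2,4,6-tris(benzyloxy)phenyl]propan-1-one (mixture of racemic diastereomers) | COCOC(C(O)c1c(OCc2ccccc2)cc(OCc2ccccc2)cc1OCc1ccccc1)C(=O)c1ccc(OCc2ccccc2)c(OCOC)c1
F3 | step 8 | 3,5-bis(benzyloxy)phenol | Oc1cc(OCc2ccccc2)cc(OCc2ccccc2)c1
F4 | step 8 | 3,5-bis(benzyloxy)-2-iodophenol | Oc1cc(OCc2ccccc2)cc(OCc2ccccc2)c1I
F5 | step 8 | 1,5-bis(benzyloxy)-2-iodo-3-(methoxymethoxy)benzene | COCOc1cc(OCc2ccccc2)cc(OCc2ccccc2)c1I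
F6 | step 8 | racemic 1-[2,4-bis(benzyloxy)-6-(methoxymethoxy)phenyl]-3-[4-(benzyloxy)-3-(methoxymethoxy)phenyl]-2-(methoxymethoxy)propane-1,3-dione | COCOC(C(=O)c1c(OCOC)cc(OCc2ccccc2)cc1OCc1ccccc1)C(=O)c1ccc(OCc2ccccc2)c(OCOC)c1
F7 | step 9 | 5,7-bis(benzyloxy)-2-[4-(benzyloxy)-3-(methoxymethoxy)phenyl]-3-(methoxymethoxy)-4H-chromen-4-one | O=c1c(OCOC)c(-c2ccc(OCc3ccccc3)c(OCOC)c2)oc2cc(OCc3ccccc3)cc(OCc3ccccc3)c12
F8 | step 10 | 5,7-bis(benzyloxy)-2-{4-(benzyloxy)-3-[(2,2,2-trichloroethoxy)sulfonyloxy]phenyl}-4-oxo-4H-chromen-3-yl 2,2,2-trichloroethyl sulfate | O=c1c(OS(=O)(=O)OCC(Cl)(Cl)Cl)c(-c2ccc(OCc3ccccc3)c(OS(=O)(=O)OCC(Cl)(Cl)Cl)c2)oc2cc(OCc3ccccc3)cc(OCc3ccccc3)c12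
A1 | alternative 1 | 5,7-bis(benzyloxy)-2-(2,2-dioxido-1,3,2-benzodioxathiol-5-yl)-4-oxo-4H-chromen-3-yl 2,2,2-trichloroethyl sulfate | O=c1c(OS(=O)(=O)OCC(Cl)(Cl)Cl)c(-c2ccc3OS(=O)(=O)Oc3c2)oc2cc(OCc3ccccc3)cc(OCc3ccccc3)c12
A2 | alternative 1 | 5,7-bis(benzyloxy)-2-(3,4-dihydroxyphenyl)-4-oxo-4H-chromen-3-yl 2,2,2-trichloroethyl sulfate | O=c1c(OS(=O)(=O)OCC(Cl)(Cl)Cl)c(-c2ccc(O)c(O)c2)oc2cc(OCc3ccccc3)cc(OCc3ccccc3)c12
A3 | alternative 1 | 1,1'-sulfonyldiimidazole | O=S(=O)(n1ccnc1)n1ccnc1
A4 | alternative 1 | caesium carbonate, Cs2CO3 | [Cs+].[Cs+].[O-]C([O-])=O
A5 | alternative 1 | quercetin | O=c1c(O)c(-c2ccc(O)c(O)c2)oc2cc(O)cc(O)c12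
A6 | alternative 2 | racemic 2-[4-(benzyloxy)-3-(methoxymethoxy)phenyl]-5,7-dihydroxychroman-4-one | O=C1CC(c2ccc(OCc3ccccc3)c(OCOC)c2)Oc2cc(O)cc(O)c12
A7 | alternative 2 | methyl (8E)-9-[4-(benzyloxy)-3-(methoxymethoxy)phenyl]-3,5,7-trioxonon-8-enoate | COC(=O)CC(=O)CC(=O)CC(=O)/C=C/c1ccc(OCc2ccccc2)c(OCOC)c1
A8 | alternative 2 | magnesium methoxide, Mg(OMe)2 | [Mg+2].[O-]C.[O-]C
A9 | alternative 3 | 5,7-bis(benzyloxy)-2-[4-(benzyloxy)-3-(methoxymethoxy)phenyl]-2-(tert-butyldimethylsilyloxy)-3-(methoxymethoxy)chroman (mixture of racemic diastereomers) | COCOC1Cc2c(OCc3ccccc3)cc(OCc3ccccc3)cc2OC1(O[Si](C)(C)C(C)(C)C)c1ccc(OCc2ccccc2)c(OCOC)c1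
A10 | alternative 3 | 3,5-bis(benzyloxy)-2-formylphenyl tert-butyl carbonate | CC(C)(C)OC(=O)Oc1cc(OCc2ccccc2)cc(OCc2ccccc2)c1C=O
A11 | alternative 3 | tert-butyl({(Z)-1-[4-(benzyloxy)-3-(methoxymethoxy)phenyl]-2-(methoxymethoxy)ethenyl}oxy)dimethylsilane | COCO/C=C(\O[Si](C)(C)C(C)(C)C)c1ccc(OCc2ccccc2)c(OCOC)c1
A12 | alternative 3 | sodium borohydride, NaBH4 | [Na+].[BH4-]
A13 | alternative 3 | 3,5-bis(benzyloxy)-6-methylidenecyclohexa-2,4-dien-1-one | C=C1C(=O)C=C(OCc2ccccc2)C=C1OCc1ccccc1
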